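## Retrosynthetic overview

1. Rhopaloic acid A (30) ⇐ methyl oxanylacetate 25; the exocyclic methylene (Mannich, then elimination) and the free acid are installed last.
2. The route rests on the oxane, the only ring: O1–C2–Cα–CO2H is a β-alkoxy acid, so C2 can serve as the β-carbon of an (E)-β-alkoxyacrylate built on the C6 oxygen. The C2–C3 bond is cut, and C3 becomes a primary radical released from a carboxyl group (N-acyloxyphthalimide 21).
3. 21 ⇐ hydroxy ester 14, by oxa-Michael addition to methyl propiolate and exchange of the tert-butyl ester for the phthalimidoyl ester.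
4. 14 ⇐ imide 10, with the C5 stereocentre set by auxiliary-controlled Michael addition to tert-butyl acrylate; 10 ⇐ C18 acid 7 ⇐ (2E,6E)-farnesyl bromide plus a C3 Grignard reagent.
5. Ring order: a single ring, the oxane, closed in step 9.

Key step: step 9

Assumption: commercial (2E,6E)-farnesyl bromide is taken as geometrically pure. "Homofarnesyl" means the (3E,7E)-4,8,12-trimethyltrideca-3,7,11-trien-1-yl group. Ring locants are O1, C2 (carries the acrylic acid), C3, C4, C5 (carries homofarnesyl), C6.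

Remark on the chain: C5 carries homofarnesyl, not farnesyl, so the imide must derive from the C18 acid 7 (farnesyl plus three carbons). Acid 7 is built from stereodefined farnesyl bromide. A Claisen rearrangement of nerolidol would give the farnesylacetate skeleton, one carbon short, and would give little control over the new trisubstituted olefin.

## Route

Step 1
Reactants: 1 (2E,6E)-farnesyl bromide; 2 3-chloropropan-1-ol
Product: 5 (5E,9E)-6,10,14-trimethylpentadeca-5,9,13-trien-1-ol, via chloromagnesium 3-chloropropan-1-olate 3 (not isolated), via 3-(chloromagnesiooxy)propylmagnesium chloride 4 (not isolated)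
Conditions: 2 (1.5 equiv), i-PrMgCl (1.5 equiv), THF, −20 °C; Mg turnings, THF, reflux; then 1, Li2CuCl4 (3 mol%), THF, −20 → 0 °C; aq. NH4Cl
Reagents that add atoms: none
Why: Copper-catalysed (Kochi-type) coupling of an alkoxide-protected Grignard reagent with a primary allylic bromide should go by attack at the unhindered α-carbon, not at the γ-carbon that would become quaternary, and should keep the 2E geometry.

Step 2
Reactants: 5 (5E,9E)-6,10,14-trimethylpentadeca-5,9,13-trien-1-ol
Product: 7 (5E,9E)-6,10,14-trimethylpentadeca-5,9,13-trienoic acid, via aldehyde 6 (not isolated)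
Conditions: TEMPO (20 mol%), PhI(OAc)2 (2.2 equiv), MeCN/H2O (1:1), rt
Reagents that add atoms: water, O
Why: Nitroxyl-catalysed oxidation takes the primary alcohol to the aldehyde and, through its hydrate, to the acid, while isolated trisubstituted olefins are inert to the oxoammonium salt and to PhI(OAc)2.

Step 3
Reactants: 7 (5E,9E)-6,10,14-trimethylpentadeca-5,9,13-trienoic acid; 8 (R)-4-benzyloxazolidin-2-one
Product: 10 (4R)-4-benzyl-3-[(5E,9E)-6,10,14-trimethylpentadeca-5,9,13-trienoyl]-1,3-oxazolidin-2-one, via mixed pivalic anhydride 9 (not isolated)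
Conditions: PivCl (1.1 equiv), Et3N (2.5 equiv), THF, −20 °C; then 8, LiCl, −20 °C → rt
Reagents that add atoms: none
Why: N-acylation of the oxazolidinone through the mixed anhydride occurs at the less hindered acyl carbon and sets no new stereocentre.

Step 4
Reactants: 10 (4R)-4-benzyl-3-[(5E,9E)-6,10,14-trimethylpentadeca-5,9,13-trienoyl]-1,3-oxazolidin-2-one; 11 tert-butyl acrylate
Product: 13 tert-butyl (4S,7E,11E)-4-{[(4R)-4-benzyl-2-oxo-1,3-oxazolidin-3-yl]carbonyl}-8,12,16-trimethylheptadeca-7,11,15-trienoate, via trichlorotitanium (Z)-enolate 12 (not isolated)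
Conditions: TiCl4 (1.05 equiv), i-Pr2NEt (1.1 equiv), CH2Cl2, 0 °C; then 11 (2 equiv), 0 °C; aq. NH4Cl
Reagents that add atoms: none
Why: In this Evans titanium-enolate Michael addition the chelated (Z)-enolate is attacked by the acrylate on the face away from the benzyl group, the same sense as auxiliary-controlled alkylation, which sets the future C5 as 4S; the amine-buffered medium leaves no free protic acid to attack the polyene.

Step 5
Reactants: 13 tert-butyl (4S,7E,11E)-4-{[(4R)-4-benzyl-2-oxo-1,3-oxazolidin-3-yl]carbonyl}-8,12,16-trimethylheptadeca-7,11,15-trienoate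
Product: 14 tert-butyl (4S,7E,11E)-4-(hydroxymethyl)-8,12,16-trimethylheptadeca-7,11,15-trienoate
Conditions: LiBH4 (2 equiv), MeOH (2 equiv), THF, 0 °C; aqueous work-up; use 14 without storage
Reagents that add atoms: none
Why: Reductive removal of the auxiliary by hydride attack at the activated exocyclic imide carbonyl spares the hindered tert-butyl ester and, being non-basic, should not epimerise the α-centre.

Step 6
Reactants: 14 tert-butyl (4S,7E,11E)-4-(hydroxymethyl)-8,12,16-trimethylheptadeca-7,11,15-trienoate; 15 methyl propiolate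
Product: 16 tert-butyl (4S,7E,11E)-4-({[(1E)-3-methoxy-3-oxoprop-1-en-1-yl]oxy}methyl)-8,12,16-trimethylheptadeca-7,11,15-trienoate
Conditions: 15 (1.5 equiv), N-methylmorpholine (0.5 equiv), CH2Cl2, rt
Reagents that add atoms: none
Why: Amine-catalysed oxa-Michael addition of a primary alcohol to an ynoate should give the (E)-β-alkoxyacrylate, the favoured geometry for this addition.

Step 7
Reactants: 16 tert-butyl (4S,7E,11E)-4-({[(1E)-3-methoxy-3-oxoprop-1-en-1-yl]oxy}methyl)-8,12,16-trimethylheptadeca-7,11,15-trienoate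
Product: 18 (4S,7E,11E)-4-({[(1E)-3-methoxy-3-oxoprop-1-en-1-yl]oxy}methyl)-8,12,16-trimethylheptadeca-7,11,15-trienoic acid, via trimethylsilyl ester 17 (not isolated)
Conditions: Me3SiOTf (3 equiv), 2,6-lutidine (5 equiv), CH2Cl2, 0 °C; then H2O/MeOH, rt
Reagents that add atoms: none
Why: Silyl-triflate dealkylation of the tert-butyl ester (O-silylation, loss of isobutene under lutidine buffering, hydrolysis of the silyl ester) avoids protic acid, so the trisubstituted olefins should not be protonated and the methyl ester of the vinylogous carbonate should stay.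

Step 8
Reactants: 18 (4S,7E,11E)-4-({[(1E)-3-methoxy-3-oxoprop-1-en-1-yl]oxy}methyl)-8,12,16-trimethylheptadeca-7,11,15-trienoic acid; 19 N-hydroxyphthalimide
Product: 21 1,3-dioxoisoindolin-2-yl (4S,7E,11E)-4-({[(1E)-3-methoxy-3-oxoprop-1-en-1-yl]oxy}methyl)-8,12,16-trimethylheptadeca-7,11,15-trienoate, via O-acylisourea 20 (not isolated)
Conditions: 19 (1.1 equiv), DIC (1.1 equiv), DMAP (10 mol%), CH2Cl2, rt
Reagents that add atoms: none
Why: Carbodiimide (Steglich-type) esterification of a primary alkanoic acid with N-hydroxyphthalimide is a standard way to make the redox-active ester, and the capped hydroxyl cannot lactonise.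

Step 9
Reactants: 21 1,3-dioxoisoindolin-2-yl (4S,7E,11E)-4-({[(1E)-3-methoxy-3-oxoprop-1-en-1-yl]oxy}methyl)-8,12,16-trimethylheptadeca-7,11,15-trienoate
Product: 25 methyl 2-{(2R,5S)-5-[(3E,7E)-4,8,12-trimethyltrideca-3,7,11-trien-1-yl]oxan-2-yl}acetate, via primary C3 radical 22 (not isolated), via α-ester radical 23 (not isolated), via ester enolate 24 (not isolated)
Conditions: undivided cell, reticulated vitreous carbon cathode, sacrificial Mg anode, n-Bu4NBF4 (0.1 M), DMF, 0.01 M in 21, (CF3)2CHOH (3 equiv), constant current (ca. 2.5 F/mol), rt, Ar; aq. NH4Cl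
Reagents that add atoms: none
Why: Electron transfer from the cathode into the phthalimide unit of 21, which is reduced well before the alkoxyacrylate or the isolated olefins, is followed by N–O scission and loss of CO2 to give primary radical 22, whose addition to C2 gives α-ester radical 23; this is reduced to enolate 24 and protonated by (CF3)2CHOH. The closest known reactions are the electroreductive decarboxylative Giese addition of N-acyloxyphthalimides to acrylates and the tin-hydride cyclisation of alkyl radicals onto β-alkoxyacrylates. The oxane is closed in a 6-exo-trig mode by the new C2–C3 bond. C2 is controlled by the existing C5 centre through a chair-like transition state in which the homofarnesyl group and the (E)-acrylate arm are both pseudo-equatorial, which should give the 2,5-trans (2R,5S) ring. The step needs the radical to choose the acrylate over the trisubstituted olefins, over allylic hydrogen transfer and over quenching by the medium; the polarity match between the nucleophilic alkyl radical and the electron-poor acceptor, high dilution and a current low enough that only the phthalimide ester is reduced should secure this, while the sacrificial Mg anode keeps every oxidant away from the polyene.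

Step 10
Reactants: 25 methyl 2-{(2R,5S)-5-[(3E,7E)-4,8,12-trimethyltrideca-3,7,11-trien-1-yl]oxan-2-yl}acetate
Product: 27 methyl 3-(dimethylamino)-2-{(2R,5S)-5-[(3E,7E)-4,8,12-trimethyltrideca-3,7,11-trien-1-yl]oxan-2-yl}propanoate (both epimers at the propanoate C2), via lithium enolate 26 (not isolated)
Conditions: LiN(i-Pr)2 (1.15 equiv), THF, −78 °C; then CH2=NMe2+ I− (1.5 equiv), −78 → 0 °C
Reagents that add atoms: dimethylmethyleneiminium iodide (Eschenmoser's salt), C=[N+](C)C.[I-]
Why: This ester enolate Mannich reaction is run at −78 °C, where the β-alkoxy enolate should not ring-open by E1cB elimination; the ring stereocentres are not deprotonated and the new Cα centre is removed in the next step.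

Step 11
Reactants: 27 methyl 3-(dimethylamino)-2-{(2R,5S)-5-[(3E,7E)-4,8,12-trimethyltrideca-3,7,11-trien-1-yl]oxan-2-yl}propanoate
Product: 29 methyl 2-{(2R,5S)-5-[(3E,7E)-4,8,12-trimethyltrideca-3,7,11-trien-1-yl]oxan-2-yl}prop-2-enoate, via trimethylammonium iodide 28 (not isolated)
Conditions: MeI (10 equiv), MeOH, rt; evaporate; DBU (2 equiv), CH2Cl2, rt
Reagents that add atoms: none
Why: Exhaustive N-methylation followed by base-induced E1cB (Hofmann-type) loss of trimethylamine can only place the new double bond toward the aminomethyl carbon, giving the α-methylene ester.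

Step 12
Reactants: 29 methyl 2-{(2R,5S)-5-[(3E,7E)-4,8,12-trimethyltrideca-3,7,11-trien-1-yl]oxan-2-yl}prop-2-enoate
Product: 30 rhopaloic acid A, 2-{(2R,5S)-5-[(3E,7E)-4,8,12-trimethyltrideca-3,7,11-trien-1-yl]oxan-2-yl}prop-2-enoic acid
Conditions: LiOH·H2O (4 equiv), THF/H2O (3:1), rt; then 1 M HCl, 0 °C, to pH 3
Reagents that add atoms: lithium hydroxide, [Li+].[OH-]
Why: Saponification of the methyl ester in an alcohol-free medium avoids alkoxide conjugate addition to the acrylate, and the allylic C2–H is not acidic enough under these conditions to put the ring stereocentres at risk.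

## Compound list

1 | (2E,6E)-farnesyl bromide, (2E,6E)-1-bromo-3,7,11-trimethyldodeca-2,6,10-triene | BrC/C=C(\C)CC/C=C(\C)CCC=C(C)C | starting material
2 | 3-chloropropan-1-ol | OCCCCl | starting material
3 | chloromagnesium 3-chloropropan-1-olate | ClCCCO[Mg]Cl | intermediate (not isolated)
4 | 3-(chloromagnesiooxy)propylmagnesium chloride | Cl[Mg]CCCO[Mg]Cl | intermediate (not isolated)
5 | (5E,9E)-6,10,14-trimethylpentadeca-5,9,13-trien-1-ol | OCCCC/C=C(\C)CC/C=C(\C)CCC=C(C)C | intermediate
6 | (5E,9E)-6,10,14-trimethylpentadeca-5,9,13-trienal | O=CCCC/C=C(\C)CC/C=C(\C)CCC=C(C)C | intermediate (not isolated)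
7 | (5E,9E)-6,10,14-trimethylpentadeca-5,9,13-trienoic acid | OC(=O)CCC/C=C(\C)CC/C=C(\C)CCC=C(C)C | intermediate
8 | (R)-4-benzyloxazolidin-2-one | O=C1N[C@H](Cc2ccccc2)CO1 | starting material
9 | mixed anhydride of 7 with pivalic acid | CC(C)(C)C(=O)OC(=O)CCC/C=C(\C)CC/C=C(\C)CCC=C(C)C | intermediate (not isolated)
10 | (4R)-4-benzyl-3-[(5E,9E)-6,10,14-trimethylpentadeca-5,9,13-trienoyl]-1,3-oxazolidin-2-one | O=C(CCC/C=C(\C)CC/C=C(\C)CCC=C(C)C)N1[C@H](Cc2ccccc2)COC1=O | intermediate
11 | tert-butyl acrylate | C=CC(=O)OC(C)(C)C | starting material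
12 | trichlorotitanium (Z)-enolate of 10 | Cl[Ti](Cl)(Cl)O/C(=C\CC/C=C(\C)CC/C=C(\C)CCC=C(C)C)N1[C@H](Cc2ccccc2)COC1=O | intermediate (not isolated)
13 | tert-butyl (4S,7E,11E)-4-{[(4R)-4-benzyl-2-oxo-1,3-oxazolidin-3-yl]carbonyl}-8,12,16-trimethylheptadeca-7,11,15-trienoate | CC(C)(C)OC(=O)CC[C@H](CC/C=C(\C)CC/C=C(\C)CCC=C(C)C)C(=O)N1[C@H](Cc2ccccc2)COC1=O | intermediate
14 | tert-butyl (4S,7E,11E)-4-(hydroxymethyl)-8,12,16-trimethylheptadeca-7,11,15-trienoate | CC(C)(C)OC(=O)CC[C@H](CC/C=C(\C)CC/C=C(\C)CCC=C(C)C)CO | intermediate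
15 | methyl propiolate | C#CC(=O)OC | starting material
16 | tert-butyl (4S,7E,11E)-4-({[(1E)-3-methoxy-3-oxoprop-1-en-1-yl]oxy}methyl)-8,12,16-trimethylheptadeca-7,11,15-trienoate | CC(C)(C)OC(=O)CC[C@H](CC/C=C(\C)CC/C=C(\C)CCC=C(C)C)CO/C=C/C(=O)OC | intermediate
17 | trimethylsilyl ester of 18 | C[Si](C)(C)OC(=O)CC[C@H](CC/C=C(\C)CC/C=C(\C)CCC=C(C)C)CO/C=C/C(=O)OC | intermediate (not isolated)
18 | (4S,7E,11E)-4-({[(1E)-3-methoxy-3-oxoprop-1-en-1-yl]oxy}methyl)-8,12,16-trimethylheptadeca-7,11,15-trienoic acid | OC(=O)CC[C@H](CC/C=C(\C)CC/C=C(\C)CCC=C(C)C)CO/C=C/C(=O)OC | intermediate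
19 | N-hydroxyphthalimide | ON1C(=O)c2ccccc2C1=O | starting material
20 | O-acylisourea from 18 and N,N'-diisopropylcarbodiimide | CC(C)N=C(NC(C)C)OC(=O)CC[C@H](CC/C=C(\C)CC/C=C(\C)CCC=C(C)C)CO/C=C/C(=O)OC | intermediate (not isolated)
21 | 1,3-dioxoisoindolin-2-yl (4S,7E,11E)-4-({[(1E)-3-methoxy-3-oxoprop-1-en-1-yl]oxy}methyl)-8,12,16-trimethylheptadeca-7,11,15-trienoate (key-step precursor) | COC(=O)/C=C/OC[C@@H](CC/C=C(\C)CC/C=C(\C)CCC=C(C)C)CCC(=O)ON1C(=O)c2ccccc2C1=O | intermediate
22 | primary C3 radical formed from 21 by loss of phthalimide anion and CO2 | COC(=O)/C=C/OC[C@@H](CC/C=C(\C)CC/C=C(\C)CCC=C(C)C)C[CH2] | intermediate (not isolated)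
23 | α-ester radical after 6-exo closure, (2S,5S)-oxane | COC(=O)[CH][C@H]1CC[C@H](CC/C=C(\C)CC/C=C(\C)CCC=C(C)C)CO1 | intermediate (not isolated)
24 | ester enolate of 25 (magnesium counter-ion) | COC([O-])=C[C@H]1CC[C@H](CC/C=C(\C)CC/C=C(\C)CCC=C(C)C)CO1 | intermediate (not isolated)
25 | methyl 2-{(2R,5S)-5-[(3E,7E)-4,8,12-trimethyltrideca-3,7,11-trien-1-yl]oxan-2-yl}acetate (key-step product, 2,5-trans) | COC(=O)C[C@H]1CC[C@H](CC/C=C(\C)CC/C=C(\C)CCC=C(C)C)CO1 | intermediate
26 | lithium enolate of 25 | COC(O[Li])=C[C@H]1CC[C@H](CC/C=C(\C)CC/C=C(\C)CCC=C(C)C)CO1 | intermediate (not isolated)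
27 | methyl 3-(dimethylamino)-2-{(2R,5S)-5-[(3E,7E)-4,8,12-trimethyltrideca-3,7,11-trien-1-yl]oxan-2-yl}propanoate, both epimers at the propanoate C2 | COC(=O)C(CN(C)C)[C@H]1CC[C@H](CC/C=C(\C)CC/C=C(\C)CCC=C(C)C)CO1 | intermediate
28 | trimethylammonium iodide from 27 | COC(=O)C(C[N+](C)(C)C)[C@H]1CC[C@H](CC/C=C(\C)CC/C=C(\C)CCC=C(C)C)CO1.[I-] | intermediate (not isolated)
29 | methyl 2-{(2R,5S)-5-[(3E,7E)-4,8,12-trimethyltrideca-3,7,11-trien-1-yl]oxan-2-yl}prop-2-enoate | C=C(C(=O)OC)[C@H]1CC[C@H](CC/C=C(\C)CC/C=C(\C)CCC=C(C)C)CO1 | intermediate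
30 | rhopaloic acid A | C=C(C(=O)O)[C@H]1CC[C@H](CC/C=C(\C)CC/C=C(\C)CCC=C(C)C)CO1 | target

## Step count and risks

Total step count: 12. Longest linear sequence: 12 steps (from 1 and 2 to 30).

Steps most likely to fail:

Step 9. The primary radical may be quenched before it closes the ring: by hydrogen transfer from the medium, by intramolecular hydrogen transfer from the allylic CH2 of the side chain, or by attack on the nearest trisubstituted olefin. The chair preference at C5 may also be too weak, so that 2,5-cis material forms alongside the trans ring. The fallback builds the same bond polarity in reverse, by oxygen attack instead of radical attack, and sets out from hydroxy ester 14. Reduction of 14 with i-Bu2AlH (2.2 equiv, CH2Cl2, −78 °C) should give the lactol (5S)-5-[(3E,7E)-4,8,12-trimethyltrideca-3,7,11-trien-1-yl]oxan-2-ol F1. Wittig reaction of F1 with Ph3P=CHCO2Me (toluene, 80 °C) should open it to methyl (2E,6R,9E,13E)-6-(hydroxymethyl)-10,14,18-trimethylnonadeca-2,9,13,17-tetraenoate F2; its stereocentre has the same spatial arrangement as C5 of 25, and the descriptor changes only through CIP priorities. KOt-Bu (0.1 equiv, THF, 0 °C) should then close F2 by a reversible intramolecular oxa-Michael addition that settles on the diequatorial 2,5-trans ester, so the fallback comes back to the route at 25. The same base treatment could also be used to equilibrate cis-contaminated 25 from the electrochemical step.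

Step 4. TiCl4 and traces of HCl may start hydrochlorination or cation–olefin cyclisation of the polyene, or the acrylate may add with eroded facial selectivity. The fallback sets the centre by enolate alkylation under basic conditions and sets out from imide 10. Deprotonation with NaN(SiMe3)2 (THF, −78 °C) gives the sodium (Z)-enolate of 10 F3. Allyl iodide should then give (4R)-4-benzyl-3-[(2S,5E,9E)-6,10,14-trimethyl-2-(prop-2-en-1-yl)pentadeca-5,9,13-trienoyl]-1,3-oxazolidin-2-one F4, with attack again on the face away from the benzyl group. LiBH4 (MeOH, THF, 0 °C) should give (2S,5E,9E)-6,10,14-trimethyl-2-(prop-2-en-1-yl)pentadeca-5,9,13-trien-1-ol F5. Methyl propiolate with N-methylmorpholine should give methyl (2E)-3-{[(2S,5E,9E)-6,10,14-trimethyl-2-(prop-2-en-1-yl)pentadeca-5,9,13-trien-1-yl]oxy}prop-2-enoate F6. 9-BBN (THF, 0 °C → rt) should hydroborate only the monosubstituted olefin, giving the B-alkyl-9-borabicyclo[3.3.1]nonane adduct of F6 F7. NaBO3·4H2O (THF/H2O) should oxidise F7 to methyl (2E)-3-{[(2S,5E,9E)-2-(3-hydroxypropyl)-6,10,14-trimethylpentadeca-5,9,13-trien-1-yl]oxy}prop-2-enoate F8. TEMPO/PhI(OAc)2 in MeCN/H2O, passing through methyl (2E)-3-{[(2S,5E,9E)-6,10,14-trimethyl-2-(3-oxopropyl)pentadeca-5,9,13-trien-1-yl]oxy}prop-2-enoate F9, should give acid 18, where the fallback rejoins the route. It also bypasses steps 5 to 7.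

Step 7. The tert-butyl cation or the silyl triflate may attack the electron-rich olefins or the enol ether, or dealkylation may stall before completion. The fallback removes the tert-butyl group under basic conditions and unmasks the acid by palladium catalysis; it sets out from hydroxy ester 14. KOt-Bu (0.2 equiv, THF, 0 °C → rt) should lactonise 14 to (5S)-5-[(3E,7E)-4,8,12-trimethyltrideca-3,7,11-trien-1-yl]oxan-2-one F10. KOH (1.05 equiv, MeOH/H2O), then evaporation, should give potassium (4S,7E,11E)-4-(hydroxymethyl)-8,12,16-trimethylheptadeca-7,11,15-trienoate F11. Allyl bromide in DMF should alkylate only the carboxylate, giving prop-2-en-1-yl (4S,7E,11E)-4-(hydroxymethyl)-8,12,16-trimethylheptadeca-7,11,15-trienoate F12, which is used at once. Methyl propiolate with N-methylmorpholine should give prop-2-en-1-yl (4S,7E,11E)-4-({[(1E)-3-methoxy-3-oxoprop-1-en-1-yl]oxy}methyl)-8,12,16-trimethylheptadeca-7,11,15-trienoate F13. Pd(PPh3)4 (5 mol%) with morpholine in THF should then release acid 18, where the fallback rejoins the route.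

Further compounds
F1 | step 9 | (5S)-5-[(3E,7E)-4,8,12-trimethyltrideca-3,7,11-trien-1-yl]oxan-2-ol (anomer mixture) | OC1CC[C@H](CC/C=C(\C)CC/C=C(\C)CCC=C(C)C)CO1
F2 | step 9 | methyl (2E,6R,9E,13E)-6-(hydroxymethyl)-10,14,18-trimethylnonadeca-2,9,13,17-tetraenoate | COC(=O)/C=C/CC[C@H](CC/C=C(\C)CC/C=C(\C)CCC=C(C)C)CO
F3 | step 4 | sodium (Z)-enolate of 10 | [Na]O/C(=C\CC/C=C(\C)CC/C=C(\C)CCC=C(C)C)N1[C@H](Cc2ccccc2)COC1=O
F4 | step 4 | (4R)-4-benzyl-3-[(2S,5E,9E)-6,10,14-trimethyl-2-(prop-2-en-1-yl)pentadeca-5,9,13-trienoyl]-1,3-oxazolidin-2-one | C=CC[C@H](CC/C=C(\C)CC/C=C(\C)CCC=C(C)C)C(=O)N1[C@H](Cc2ccccc2)COC1=O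
F5 | step 4 | (2S,5E,9E)-6,10,14-trimethyl-2-(prop-2-en-1-yl)pentadeca-5,9,13-trien-1-ol | C=CC[C@H](CC/C=C(\C)CC/C=C(\C)CCC=C(C)C)CO
F6 | step 4 | methyl (2E)-3-{[(2S,5E,9E)-6,10,14-trimethyl-2-(prop-2-en-1-yl)pentadeca-5,9,13-trien-1-yl]oxy}prop-2-enoate | C=CC[C@H](CC/C=C(\C)CC/C=C(\C)CCC=C(C)C)CO/C=C/C(=O)OC
F7 | step 4 | methyl (2E)-3-{[(2R,5E,9E)-2-[3-(9-borabicyclo[3.3.1]nonan-9-yl)propyl]-6,10,14-trimethylpentadeca-5,9,13-trien-1-yl]oxy}prop-2-enoate | COC(=O)/C=C/OC[C@@H](CC/C=C(\C)CC/C=C(\C)CCC=C(C)C)CCCB1C2CCCC1CCC2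
F8 | step 4 | methyl (2E)-3-{[(2S,5E,9E)-2-(3-hydroxypropyl)-6,10,14-trimethylpentadeca-5,9,13-trien-1-yl]oxy}prop-2-enoate | COC(=O)/C=C/OC[C@@H](CC/C=C(\C)CC/C=C(\C)CCC=C(C)C)CCCO
F9 | step 4 | methyl (2E)-3-{[(2S,5E,9E)-6,10,14-trimethyl-2-(3-oxopropyl)pentadeca-5,9,13-trien-1-yl]oxy}prop-2-enoate | COC(=O)/C=C/OC[C@@H](CC/C=C(\C)CC/C=C(\C)CCC=C(C)C)CCC=O
F10 | step 7 | (5S)-5-[(3E,7E)-4,8,12-trimethyltrideca-3,7,11-trien-1-yl]oxan-2-one | O=C1CC[C@H](CC/C=C(\C)CC/C=C(\C)CCC=C(C)C)CO1
F11 | step 7 | potassium (4S,7E,11E)-4-(hydroxymethyl)-8,12,16-trimethylheptadeca-7,11,15-trienoate | [K+].[O-]C(=O)CC[C@H](CC/C=C(\C)CC/C=C(\C)CCC=C(C)C)CO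
F12 | step 7 | prop-2-en-1-yl (4S,7E,11E)-4-(hydroxymethyl)-8,12,16-trimethylheptadeca-7,11,15-trienoate | C=CCOC(=O)CC[C@H](CC/C=C(\C)CC/C=C(\C)CCC=C(C)C)CO
F13 | step 7 | prop-2-en-1-yl (4S,7E,11E)-4-({[(1E)-3-methoxy-3-oxoprop-1-en-1-yl]oxy}methyl)-8,12,16-trimethylheptadeca-7,11,15-trienoate | C=CCOC(=O)CC[C@H](CC/C=C(\C)CC/C=C(\C)CCC=C(C)C)CO/C=C/C(=O)OC
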